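## Structural features

The target is a 2(5H)-furanone, labelled here O1, C2 (lactone carbonyl), C3 (enol carbon with a free acidic OH), C4 and C5. C4 carries ring A (3,4-dihydroxy-5-prenylphenyl). The quaternary C5 carries the methyl ester carbon C6 and the benzylic methylene C7, which leads to ring B (4-hydroxy-3-prenylphenyl, attached para to its hydroxyl). C5 is the only stereocentre; it is fully substituted, has no stereogenic neighbour and is S-configured (priorities O1 > C6 > C4 > C7), so it must be set by absolute control in the step that creates it. Fragile elements are the two electron-rich prenyl alkenes, each ortho to a phenol (acid closes them to chromans; electrophiles and radicals attack them), the air-sensitive catechol of ring A, and the enolised α-keto lactone, which should not meet base once C3–OH is free. The methyl ester must survive every deprotection. The real difficulty is the enantioselective construction of an oxygen-bearing quaternary carbon flanked by an ester, a tetrasubstituted alkene and a benzyl group. The key step uses the fact that C5 holds both O1 and C7: these are the two ends of a C5=C7 acrylate alkene, and the C2 carboxyl sits cis to C5 across C3=C4. Adding the ring B aryl group to C7 and the carboxylate oxygen to C5 therefore makes the benzyl bond, the ring and the stereocentre at once from a flat, achiral dienoic acid.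

## Logic of the disconnections

**24 from 23 from 22.** The cuts are the three O–CH2 acetal bonds (two on ring A, one on the C3 enol oxygen) and, before them, the O–acyl bond on ring B. Acetals are used on ring A and C3 because those oxygens must pass through strong base, triflation and palladium chemistry. An acyl group is used on ring B because that oxygen sits para to a diazonium group in 21, where a free phenol would collapse to a quinone diazide. The forward steps must avoid protic acid (chroman formation) and must apply any base while the C3 oxygen is still capped, which fixes the order: acyl first, acetals last.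

**22 from 16 and 21.** The cuts are C7–aryl (ring B) and O1–C5. This removes the ring, the only stereocentre and the benzyl linkage in one stroke and leaves an achiral acyclic acid and an aryl radical precursor. The forward step must deliver the aryl radical to C7 only, close the lactone at C5, and do so under control of a chiral copper catalyst. The acid must therefore have its carboxyl cis to the acrylate unit, and strong acid must be scavenged.

**21 from 20, 19, 18, 17 and 4.** The cuts are the N–N bond of the diazonium group, the N–O bonds of the nitro group, the aryl–CH2 bond of the prenyl group and the O–acyl bond. A para-nitrophenol with an ortho bromide already holds all three positions correctly. The forward sequence must reduce the nitro group and diazotise without touching the prenyl alkene or losing the activated aryl ester.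

**16 from 15.** The cut is the alkyl–oxygen bond of the C2 ester. The two carboxyl groups (C2 and C6) must be told apart, so the C2 ester in 15 is one that fluoride cleaves while the C6 methyl ester stays. The forward step must not isomerise the C3=C4 bond or add to the acrylate.

**15 from 12 and 14; 14 from 13.** The cut is the C4–C5 single bond between two sp2 carbons. This splits the diene into an enol triflate and an α-metallated acrylate, the latter available in one step from 13. The coupling must proceed with retention of alkene geometry at a hindered, tetrasubstituted centre.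

**12 from 11.** The cut is the enol O–S bond. The geometry of C3=C4 is decided here: the sulfonyl group must end cis to the ester so that, after coupling, the carboxyl is cis to C5. The forward step therefore needs a chelated enolate.

**11 from 10 from 5 and 9; 9 from 7 and 8; 7 from 6.** The cut is the C3–C4 bond, made as an aldol bond and then oxidised. This reduces the chain to an aromatic aldehyde and a two-carbon ester that already carries the protected C3 oxygen and the fluoride-labile ester group. The aldol stereocentres need no control because both disappear.

**5 from 3 and 4; 3 from 2 from 1.** The cuts are the aryl–CH2 bond of the ring A prenyl group and the two acetal O–C bonds, and finally one O–CH3 bond. The starting aldehyde 1 has bromine, the two oxygens and the formyl group in the right places. The forward coupling must give the linear and not the branched allyl isomer.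

## Other disconnections considered

**Alternative 1:** The cut is through the two aryl–CH2 bonds of the prenyl groups. Forward, the bis(1,1-dimethylallyl) aryl ether A1 would be heated in a high-boiling tertiary aniline so that two aromatic Claisen rearrangements, each with allylic inversion and followed by tautomerisation, give A2.
- In its favour: no prenyl alkene is present before this point, so diazonium formation, radical chemistry and couplings would run on more robust intermediates. On ring A only one ortho position is free, so the regiochemistry is fixed. The remaining silyl ethers would come off with fluoride, which is kinder to ortho-prenylphenols than the Lewis acid of the chosen end-game; on these points it is the better plan.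
- Against it: it builds neither the ring nor the stereocentre, so it still needs one of the other strategies for the core. The two tertiary allyl ethers must be installed selectively (ring A needs its two hydroxyls differentiated). The complete, enol-containing butenolide must survive prolonged heating, during which loss of the allyl unit as isoprene, para migration and chroman formation compete.
- Comparison: it is a late-stage decoration that could be combined with the chosen ring construction, but it adds ether-forming steps and a harsh thermal step in exchange for alkene-free intermediates. On step count it is at best equal.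

**Alternative 2:** The cut removes O1–C5 and C3–C4, splitting the ring into the nitrile oxide A4 (C2 and C3) and the trisubstituted allylic alcohol A3 (C4 and C5). Forward, a hydroxyl-directed cycloaddition on the zinc alkoxide of A3 in the presence of a tartrate ester would give the isoxazoline A5.
- In its favour: it is a closed-shell, suprafacial process with an established mode of asymmetric induction through a substrate-bound chiral metal alkoxide. On mechanistic security of the stereocontrol it is the better plan. It forms two ring bonds in one step, equal to the chosen step, and needs neither tin nor a diazonium salt.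
- Against it: the directed asymmetric variant is established for less substituted allylic alcohols. Here oxygen must go to a fully substituted carbon of a styrene-type alkene, against the normal polarity of nitrile oxide additions to styrenes. The C4 stereocentre is made only to be destroyed. A5 is at the wrong oxidation level: N–O cleavage, imine hydrolysis, lactonisation and a two-stage oxidation of CH2OH to the methyl ester must follow, all in the presence of prenyl groups and an enol.
- Comparison: it has firmer stereochemical precedent but is four to five steps longer after the key step, whereas the chosen plan needs only two deprotections.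

**Alternative 3:** The cut is aryl–C4 and O1–C5. Forward, a zerovalent palladium catalyst with a silver base would couple the ring A iodide A6 with the axially chiral allenoic acid A7, the aryl group going to the central allene carbon and the carboxylate oxygen to C5, to give A8.
- In its favour: it closes the same ring through the same O1–C5 bond (equal on bonds and rings formed). It is a stereospecific axis-to-centre transfer and so does not depend on an untested enantiodetermining step. It brings ring A in late. All four oxygens carry the same acetal, so the end-game is one step instead of two; on these points it is the better plan.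
- Against it: the difficulty moves into A7, a tetrasubstituted allene with an α-alkoxy acid and an ester on the far terminus. It would have to be made as one antipode (Sa, if oxypalladation is anti) and would be prone to base- or metal-induced racemisation and to conjugate addition. No short enantioselective entry to such an allene is apparent.
- Comparison: downstream it is shorter and mechanistically cleaner; upstream it is longer and less certain than the achiral acid 16, which is why the chosen plan was preferred.

Key step: step 16

Remark (assumption): the sense of induction of the bis(oxazoline) cannot be transferred with confidence to this ester-substituted radical. The route is written with the (S,S) ligand; its (R,R) antipode is used instead if the first run favours the R lactone.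

Remark (assumption): stannane 4 is taken as a purchasable reagent.

## Route

Step 1
Reactants: 1 5-bromovanillin (3-bromo-4-hydroxy-5-methoxybenzaldehyde)
Product: 2 3-bromo-4,5-dihydroxybenzaldehyde
Conditions: AlCl3, pyridine, CH2Cl2, reflux; then aq. HCl
Reagents that add atoms: none
Why: AlCl3 binds the ortho hydroxy–methoxy pair and pyridine removes the methyl group by SN2 (Lewis-acid-assisted aryl methyl ether cleavage); aldehyde and bromide are untouched.

Step 2
Reactants: 2 3-bromo-4,5-dihydroxybenzaldehyde
Product: 3 3-bromo-4,5-bis(methoxymethoxy)benzaldehyde
Conditions: MOMCl, iPr2NEt, CH2Cl2, 0 °C to rt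
Reagents that add atoms: chloromethyl methyl ether, COCCl
Why: O-alkylation of both phenols (acetal formation); the methoxymethyl ethers tolerate lithium amide, triflation, palladium coupling and fluoride and can be removed later without base.

Step 3
Reactants: 3 3-bromo-4,5-bis(methoxymethoxy)benzaldehyde; 4 tributyl(3-methylbut-2-en-1-yl)stannane
Product: 5 3,4-bis(methoxymethoxy)-5-(3-methylbut-2-en-1-yl)benzaldehyde
Conditions: Pd(PPh3)4 (5 mol %), DMF, 100 °C
Reagents that add atoms: none
Why: Stille coupling; zerovalent palladium inserts into the electron-poor aryl bromide, the allylic stannane transmetalates and reductive elimination at the unsubstituted allyl terminus should give the linear prenyl arene.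

Step 4
Reactants: 6 methyl glycolate
Product: 7 methyl 2-(methoxymethoxy)acetate
Conditions: MOMCl, iPr2NEt, CH2Cl2, 0 °C to rt
Reagents that add atoms: chloromethyl methyl ether, COCCl
Why: O-alkylation of the primary alcohol gives the two-carbon unit (future C2 and C3) with its oxygen already protected.

Step 5
Reactants: 7 methyl 2-(methoxymethoxy)acetate; 8 2-(trimethylsilyl)ethanol
Product: 9 2-(trimethylsilyl)ethyl 2-(methoxymethoxy)acetate
Conditions: Ti(OiPr)4 (5 mol %), toluene, 110 °C, MeOH distilled off
Reagents that add atoms: none
Why: Titanium-alkoxide-catalysed transesterification driven by removal of methanol; the silylethyl ester is what later allows the C2 carboxyl to be freed by fluoride while the C6 methyl ester stays.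

Step 6
Reactants: 5 3,4-bis(methoxymethoxy)-5-(3-methylbut-2-en-1-yl)benzaldehyde; 9 2-(trimethylsilyl)ethyl 2-(methoxymethoxy)acetate
Product: 10 2-(trimethylsilyl)ethyl 3-[3,4-bis(methoxymethoxy)-5-(3-methylbut-2-en-1-yl)phenyl]-3-hydroxy-2-(methoxymethoxy)propanoate (mixture of syn and anti racemates)
Conditions: LiN(iPr)2, THF, −78 °C; then 5; aq. NH4Cl
Reagents that add atoms: none
Why: Aldol addition of the lithium enolate of the α-alkoxy ester to the non-enolisable aldehyde forms the C3–C4 bond; the two new stereocentres are left uncontrolled because both become sp2 in steps 7 and 8.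

Step 7
Reactants: 10 the aldol adduct
Product: 11 2-(trimethylsilyl)ethyl 3-[3,4-bis(methoxymethoxy)-5-(3-methylbut-2-en-1-yl)phenyl]-2-(methoxymethoxy)-3-oxopropanoate (racemic, enolisable)
Conditions: Dess–Martin periodinane, CH2Cl2, 0 °C to rt
Reagents that add atoms: none
Why: Dess–Martin oxidation of the benzylic secondary alcohol to the ketone under near-neutral conditions; prenyl alkene and acetals are inert.

Step 8
Reactants: 11 the β-keto ester
Product: 12 2-(trimethylsilyl)ethyl (2E)-3-[3,4-bis(methoxymethoxy)-5-(3-methylbut-2-en-1-yl)phenyl]-2-(methoxymethoxy)-3-{[(trifluoromethyl)sulfonyl]oxy}prop-2-enoate (triflate cis to the ester)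
Conditions: Tf2O, sat. aq. LiOH, toluene, 5 °C
Reagents that add atoms: trifluoromethanesulfonic anhydride, O=S(=O)(OS(=O)(=O)C(F)(F)F)C(F)(F)F
Why: O-triflation of the β-keto ester enolate; lithium holds the enolate oxygen and the ester carbonyl in a six-membered chelate, so the triflate should end cis to the ester, which is the geometry that later puts the carboxyl cis to C5.

Step 9
Reactants: 13 methyl propiolate
Product: 14 methyl 2-(tributylstannyl)prop-2-enoate
Conditions: Bu3SnH, Pd(PPh3)4 (2 mol %), THF, 0 °C to rt
Reagents that add atoms: tributyltin hydride, CCCC[SnH](CCCC)CCCC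
Why: Palladium-catalysed syn-hydrostannation of the ynoate places tin on the carbon α to the ester, giving the α-stannyl acrylate; the minor β-isomer is removed by chromatography.

Step 10
Reactants: 12 the enol triflate; 14 methyl 2-(tributylstannyl)prop-2-enoate
Product: 15 1-methyl 5-[2-(trimethylsilyl)ethyl] (3E)-3-[3,4-bis(methoxymethoxy)-5-(3-methylbut-2-en-1-yl)phenyl]-4-(methoxymethoxy)-2-methylidenepent-3-enedioate (silylethyl ester cis to the acrylate unit)
Conditions: Pd(PPh3)4 (10 mol %), CuCl, LiCl, DMSO, 60 °C
Reagents that add atoms: none
Why: Stille coupling of an enol triflate with a 1-substituted vinylstannane with retention of alkene geometry; CuCl with LiCl speeds the slow tin-to-palladium transfer of hindered partners through a vinylcopper species. This forms the C4–C5 bond.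

Step 11
Reactants: 15 the diene diester
Product: 16 (2E)-3-[3,4-bis(methoxymethoxy)-5-(3-methylbut-2-en-1-yl)phenyl]-4-(methoxycarbonyl)-2-(methoxymethoxy)penta-2,4-dienoic acid (carboxyl cis to the acrylate unit)
Conditions: TBAF, THF, 0 °C; pH 4 phosphate buffer
Reagents that add atoms: none
Why: Fluoride attacks silicon and the ester fragments to ethene and the carboxylate (β-elimination), leaving the methyl ester, the acetals and the alkene geometry untouched; the acid is used soon after isolation.

Step 12
Reactants: 17 2-bromo-4-nitrophenol
Product: 18 2-bromo-4-nitrophenyl acetate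
Conditions: Ac2O, pyridine, CH2Cl2, rt
Reagents that add atoms: acetic anhydride, CC(=O)OC(C)=O
Why: Acyl transfer to the acidic phenol; the acetate keeps the later diazonium ion from collapsing to a quinone diazide and can be removed without acid.

Step 13
Reactants: 18 2-bromo-4-nitrophenyl acetate; 4 tributyl(3-methylbut-2-en-1-yl)stannane
Product: 19 2-(3-methylbut-2-en-1-yl)-4-nitrophenyl acetate
Conditions: Pd(PPh3)4 (5 mol %), 1,4-dioxane, 100 °C
Reagents that add atoms: none
Why: Stille coupling as in step 3 on a nitro-activated aryl bromide; an amine-free solvent is used because the 4-nitrophenyl acetate is an activated ester.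

Step 14
Reactants: 19 2-(3-methylbut-2-en-1-yl)-4-nitrophenyl acetate
Product: 20 4-amino-2-(3-methylbut-2-en-1-yl)phenyl acetate
Conditions: Zn dust, AcOH, EtOAc, 0 °C to rt
Reagents that add atoms: none
Why: Dissolving-metal reduction of the nitro group, chemoselective over the trisubstituted alkene and the ester; the acidic medium keeps the aniline protonated and so suppresses O-to-N acetyl transfer, and the product is used at once.

Step 15
Reactants: 20 4-amino-2-(3-methylbut-2-en-1-yl)phenyl acetate
Product: 21 4-acetoxy-3-(3-methylbut-2-en-1-yl)benzenediazonium tetrafluoroborate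
Conditions: HBF4·OEt2, tBuONO, THF, −20 to 0 °C; Et2O to precipitate
Reagents that add atoms: tert-butyl nitrite, CC(C)(C)ON=O; tetrafluoroboric acid (diethyl ether complex), [H+].F[B-](F)(F)F
Why: Anhydrous diazotisation of the anilinium tetrafluoroborate with an alkyl nitrite; alkene-bearing arenediazonium tetrafluoroborates are routinely made this way, and low temperature with short contact protects the prenyl group and the activated acetate.

Step 16
Reactants: 16 the dienoic acid; 21 the diazonium tetrafluoroborate
Product: 22 methyl (2S)-2-[4-acetoxy-3-(3-methylbut-2-en-1-yl)benzyl]-3-[3,4-bis(methoxymethoxy)-5-(3-methylbut-2-en-1-yl)phenyl]-4-(methoxymethoxy)-5-oxo-2,5-dihydrofuran-2-carboxylate (S at the quaternary carbon C5)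
Conditions: Cu(MeCN)4PF6 (10 mol %), (S,S)-tBu-box (12 mol %), 2,6-di-tert-butylpyridine, EtOAc, 0 °C to rt, dark
Reagents that add atoms: none
Why: Monovalent copper bound to the bis(oxazoline) reduces 21 by single-electron transfer to the 4-acetoxy-3-prenylphenyl radical and N2, leaving a divalent copper carboxylate of 16. The aryl radical adds to the unsubstituted terminus C7 of the acrylate unit (Meerwein arylation polarity) and gives a tertiary C5 radical stabilised by the ester C6 and by the C3=C4 double bond. Capture of this radical by the divalent copper carboxylate gives a trivalent alkylcopper species, and C–O reductive elimination forms O1–C5 and returns monovalent copper. The closest known reaction type is the copper–bis(oxazoline)-catalysed enantioselective oxyarylation of 4-aryl-pent-4-enoic and 2-vinylbenzoic acids with arenediazonium salts, where the captured radical is benzylic; here it is ester-substituted and allylic, which is the untested element. The butenolide closes in the 5-exo-trig mode with respect to the C5=C7 alkene (O1 attacks C5, C7 stays outside the ring); closure at the other radical terminus C3 is impossible because it would give a three-membered ring. The single stereocentre C5 (S) is controlled by the chiral ligand on copper in the C–O bond-forming event, since 16 is flat and achiral. The step needs chemoselectivity for C7 over the two prenyl alkenes and their allylic hydrogens, which the much faster addition of aryl radicals to an unhindered acrylate CH2 should secure, and it needs the carboxyl cis to C5, which the geometry of 16 provides. The hindered pyridine takes up HBF4 without attacking the activated aryl acetate of 21 or binding copper.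

Step 17
Reactants: 22 the protected lactone
Product: 23 methyl (2S)-3-[3,4-bis(methoxymethoxy)-5-(3-methylbut-2-en-1-yl)phenyl]-2-[4-hydroxy-3-(3-methylbut-2-en-1-yl)benzyl]-4-(methoxymethoxy)-5-oxo-2,5-dihydrofuran-2-carboxylate
Conditions: NH4OAc, MeOH/H2O (4:1), rt
Reagents that add atoms: none
Why: Ammonium acetate-mediated methanolysis is selective for the phenolic acetate over the methyl ester and the lactone; it is done while the C3 oxygen is still capped so that the free enol never meets base.

Step 18
Reactants: 23 the ring B phenol
Product: 24 methyl (2S)-3-[3,4-dihydroxy-5-(3-methylbut-2-en-1-yl)phenyl]-4-hydroxy-2-[4-hydroxy-3-(3-methylbut-2-en-1-yl)benzyl]-5-oxo-2,5-dihydrofuran-2-carboxylate (CNP0460191.1)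
Conditions: ZnBr2, n-PrSH, CH2Cl2, 0 °C, short reaction time
Reagents that add atoms: none
Why: ZnBr2 activates each methoxymethyl acetal and the thiol captures the oxocarbenium fragment as a monothioacetal, so the two aryl acetals and the enol acetal are cleaved at low temperature without protic acid, the mildest choice for ortho-prenylphenols; the quaternary stereocentre cannot epimerise.

## Compound list

1 | 5-bromovanillin | COc1cc(C=O)cc(Br)c1O | starting material
2 | 3-bromo-4,5-dihydroxybenzaldehyde | O=Cc1cc(O)c(O)c(Br)c1 | intermediate
3 | 3-bromo-4,5-bis(methoxymethoxy)benzaldehyde | O=Cc1cc(OCOC)c(OCOC)c(Br)c1 | intermediate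
4 | tributyl(3-methylbut-2-en-1-yl)stannane | CCCC[Sn](CCCC)(CCCC)CC=C(C)C | starting material
5 | 3,4-bis(methoxymethoxy)-5-(3-methylbut-2-en-1-yl)benzaldehyde | O=Cc1cc(OCOC)c(OCOC)c(CC=C(C)C)c1 | intermediate
6 | methyl glycolate | COC(=O)CO | starting material
7 | methyl 2-(methoxymethoxy)acetate | COCOCC(=O)OC | intermediate
8 | 2-(trimethylsilyl)ethanol | C[Si](C)(C)CCO | starting material
9 | 2-(trimethylsilyl)ethyl 2-(methoxymethoxy)acetate | COCOCC(=O)OCC[Si](C)(C)C | intermediate
10 | 2-(trimethylsilyl)ethyl 3-aryl-3-hydroxy-2-(methoxymethoxy)propanoate, aryl = ring A with two methoxymethyl ethers, diastereomer mixture, racemic | C[Si](C)(C)CCOC(=O)C(OCOC)C(O)c1cc(OCOC)c(OCOC)c(CC=C(C)C)c1 | intermediate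
11 | 2-(trimethylsilyl)ethyl 3-aryl-2-(methoxymethoxy)-3-oxopropanoate, racemic | C[Si](C)(C)CCOC(=O)C(OCOC)C(=O)c1cc(OCOC)c(OCOC)c(CC=C(C)C)c1 | intermediate
12 | 2-(trimethylsilyl)ethyl (2E)-3-aryl-2-(methoxymethoxy)-3-(triflyloxy)prop-2-enoate, triflate cis to ester | C[Si](C)(C)CCOC(=O)/C(OCOC)=C(\OS(=O)(=O)C(F)(F)F)c1cc(OCOC)c(OCOC)c(CC=C(C)C)c1 | intermediate
13 | methyl propiolate | COC(=O)C#C | starting material
14 | methyl 2-(tributylstannyl)prop-2-enoate | COC(=O)C(=C)[Sn](CCCC)(CCCC)CCCC | intermediate
15 | 1-methyl 5-[2-(trimethylsilyl)ethyl] (3E)-3-aryl-4-(methoxymethoxy)-2-methylidenepent-3-enedioate | C[Si](C)(C)CCOC(=O)/C(OCOC)=C(\C(=C)C(=O)OC)c1cc(OCOC)c(OCOC)c(CC=C(C)C)c1 | intermediate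
16 | (2E)-3-aryl-4-(methoxycarbonyl)-2-(methoxymethoxy)penta-2,4-dienoic acid, carboxyl cis to the acrylate unit | OC(=O)/C(OCOC)=C(\C(=C)C(=O)OC)c1cc(OCOC)c(OCOC)c(CC=C(C)C)c1 | intermediate
17 | 2-bromo-4-nitrophenol | Oc1ccc(cc1Br)[N+](=O)[O-] | starting material
18 | 2-bromo-4-nitrophenyl acetate | CC(=O)Oc1ccc(cc1Br)[N+](=O)[O-] | intermediate
19 | 2-(3-methylbut-2-en-1-yl)-4-nitrophenyl acetate | CC(=O)Oc1ccc(cc1CC=C(C)C)[N+](=O)[O-] | intermediate
20 | 4-amino-2-(3-methylbut-2-en-1-yl)phenyl acetate | CC(=O)Oc1ccc(N)cc1CC=C(C)C | intermediate
21 | 4-acetoxy-3-(3-methylbut-2-en-1-yl)benzenediazonium tetrafluoroborate | CC(=O)Oc1ccc(cc1CC=C(C)C)[N+]#N.F[B-](F)(F)F | intermediate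
22 | methyl (2S)-2-[4-acetoxy-3-prenylbenzyl]-3-[3,4-bis(methoxymethoxy)-5-prenylphenyl]-4-(methoxymethoxy)-5-oxo-2,5-dihydrofuran-2-carboxylate | COC(=O)[C@@]1(Cc2ccc(OC(C)=O)c(CC=C(C)C)c2)OC(=O)C(OCOC)=C1c1cc(OCOC)c(OCOC)c(CC=C(C)C)c1 | intermediate
23 | methyl (2S)-3-[3,4-bis(methoxymethoxy)-5-prenylphenyl]-2-[4-hydroxy-3-prenylbenzyl]-4-(methoxymethoxy)-5-oxo-2,5-dihydrofuran-2-carboxylate | COC(=O)[C@@]1(Cc2ccc(O)c(CC=C(C)C)c2)OC(=O)C(OCOC)=C1c1cc(OCOC)c(OCOC)c(CC=C(C)C)c1 | intermediate
24 | methyl (2S)-3-[3,4-dihydroxy-5-prenylphenyl]-4-hydroxy-2-[4-hydroxy-3-prenylbenzyl]-5-oxo-2,5-dihydrofuran-2-carboxylate | COC(=O)[C@@]1(Cc2ccc(O)c(CC=C(C)C)c2)OC(=O)C(O)=C1c1cc(O)c(O)c(CC=C(C)C)c1 | target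

## Step count and least certain steps

Total: 18 steps. Longest linear sequence: 11 steps (1, 2, 3, 6, 7, 8, 10, 11, 16, 17, 18).

**Step 16 (key step).** The most likely failure is poor enantiofacial discrimination or outright racemic ring closure. The C5 radical is electron-poor at carbon yet conjugated to an alkoxy-substituted alkene, so it may be captured by divalent copper more slowly than a benzylic radical, or be oxidised in an outer-sphere process to an alkoxy-stabilised allyl cation that closes without the ligand. Hydrogen abstraction from a prenyl CH2 by the aryl radical, and conjugate addition of the carboxylate to C7 (six-membered lactone), would lower the yield.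

Fallback: it sets out from 16 and 21 and returns at 22. A classical Meerwein bromoarylation (CuBr2 catalyst, LiBr, acetone, 0 °C to rt) should add the aryl radical to C7 and transfer bromine to the C5 radical, giving (2E)-4-bromo-5-[4-acetoxy-3-prenylphenyl]-3-aryl-4-(methoxycarbonyl)-2-(methoxymethoxy)pent-2-enoic acid F1. On addition of NaHCO3 the carboxylate should displace the tertiary allylic bromide; ionisation is assisted by the C3 alkoxy group and only the five-membered closure is possible. This gives the racemic lactone F2. Preparative chromatography on a chiral stationary phase then separates 22 from its R enantiomer F3.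

**Step 8.** The risk is erosion of enol geometry. Coordination of lithium by the C2 methoxymethoxy oxygen could compete with the 1,3-dicarbonyl chelate and place part of the triflate trans to the ester; after coupling, that material would have its carboxyl trans to C5 and could not lactonise.

Fallback: it sets out from 11, returns at 16 and bypasses steps 10 and 11. The triflate is made without regard to geometry (NaH, Tf2O, CH2Cl2), giving 12 mixed with its (Z) isomer F4. The mixture is coupled under Pd(PPh3)4 catalysis with the Reformatsky reagent BrZnCH2CO2Me to the glutaconate 1-methyl 5-[2-(trimethylsilyl)ethyl] 3-aryl-4-(methoxymethoxy)pent-3-enedioate F5. Treatment of F5 with paraformaldehyde and K2CO3 in DMF follows Stobbe logic. The delocalised anion erases the C3=C4 geometry and is hydroxymethylated at C5. The alkoxide then lactonises onto the C2 ester, which is possible only when C2 is cis to C5, and E1cB opening of the six-membered lactone creates C5=C7 and releases the C2 carboxylate. The acid 16 is thus cis by construction, and any diester formed by simple dehydration stays neutral and is removed by extraction. This is a vinylogous use of the Stobbe sequence and would itself need testing.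

**Step 10.** The risk is slow transmetalation of the electron-poor, α-substituted vinylstannane to a hindered tetrasubstituted vinylpalladium species, so that protodestannylation and homocoupling of 14 and reduction or hydrolysis of 12 take over.

Fallback: it sets out from 12 and returns at 15, with the polarity of the coupling reversed. Miyaura borylation (B2pin2, PdCl2(PPh3)2, PPh3, KOPh, toluene, 50 °C) gives 2-(trimethylsilyl)ethyl (2Z)-3-aryl-2-(methoxymethoxy)-3-(4,4,5,5-tetramethyl-1,3,2-dioxaborolan-2-yl)prop-2-enoate F6. Suzuki–Miyaura coupling of F6 with methyl 2-bromoacrylate (PdCl2(dppf), K3PO4, THF/H2O, 40 °C) then gives 15.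

**Step 18.** The risk is Lewis-acid-promoted cyclisation of the newly freed ortho-prenylphenols onto their alkenes (chroman formation), thiol addition to the alkenes, or incomplete cleavage of the enol acetal.

Fallback: it sets out from 23 and returns at 24. Et3SiOTf with 2,2'-bipyridyl in CH2Cl2 at 0 °C exchanges the aryl and enol methoxymethyl ethers for triethylsilyl ethers under buffered, non-protic conditions and silylates the ring B phenol, giving methyl (2S)-3-[3,4-bis(triethylsilyloxy)-5-prenylphenyl]-5-oxo-4-(triethylsilyloxy)-2-[4-(triethylsilyloxy)-3-prenylbenzyl]-2,5-dihydrofuran-2-carboxylate F7. KHF2 in MeOH at rt then removes the phenolic and enol silyl groups under near-neutral conditions.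

## Further compounds

F1 | step 16 | (2E)-5-[4-acetoxy-3-(3-methylbut-2-en-1-yl)phenyl]-3-[3,4-bis(methoxymethoxy)-5-(3-methylbut-2-en-1-yl)phenyl]-4-bromo-4-(methoxycarbonyl)-2-(methoxymethoxy)pent-2-enoic acid, racemic | OC(=O)/C(OCOC)=C(\C(Br)(Cc1ccc(OC(C)=O)c(CC=C(C)C)c1)C(=O)OC)c1cc(OCOC)c(OCOC)c(CC=C(C)C)c1
F2 | step 16 | racemate of 22 | COC(=O)C1(Cc2ccc(OC(C)=O)c(CC=C(C)C)c2)OC(=O)C(OCOC)=C1c1cc(OCOC)c(OCOC)c(CC=C(C)C)c1
F3 | step 16 | (2R) enantiomer of 22 | COC(=O)[C@]1(Cc2ccc(OC(C)=O)c(CC=C(C)C)c2)OC(=O)C(OCOC)=C1c1cc(OCOC)c(OCOC)c(CC=C(C)C)c1
F4 | step 8 | 2-(trimethylsilyl)ethyl (2Z)-3-[3,4-bis(methoxymethoxy)-5-(3-methylbut-2-en-1-yl)phenyl]-2-(methoxymethoxy)-3-(triflyloxy)prop-2-enoate, triflate trans to ester | C[Si](C)(C)CCOC(=O)/C(OCOC)=C(/OS(=O)(=O)C(F)(F)F)c1cc(OCOC)c(OCOC)c(CC=C(C)C)c1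
F5 | step 8 | 1-methyl 5-[2-(trimethylsilyl)ethyl] 3-[3,4-bis(methoxymethoxy)-5-(3-methylbut-2-en-1-yl)phenyl]-4-(methoxymethoxy)pent-3-enedioate, mixture of double-bond isomers | COC(=O)CC(=C(OCOC)C(=O)OCC[Si](C)(C)C)c1cc(OCOC)c(OCOC)c(CC=C(C)C)c1
F6 | step 10 | 2-(trimethylsilyl)ethyl (2Z)-3-[3,4-bis(methoxymethoxy)-5-(3-methylbut-2-en-1-yl)phenyl]-2-(methoxymethoxy)-3-(4,4,5,5-tetramethyl-1,3,2-dioxaborolan-2-yl)prop-2-enoate, boron cis to ester | C[Si](C)(C)CCOC(=O)/C(OCOC)=C(\B1OC(C)(C)C(C)(C)O1)c1cc(OCOC)c(OCOC)c(CC=C(C)C)c1
F7 | step 18 | methyl (2S)-3-[3,4-bis(triethylsilyloxy)-5-(3-methylbut-2-en-1-yl)phenyl]-5-oxo-4-(triethylsilyloxy)-2-[4-(triethylsilyloxy)-3-(3-methylbut-2-en-1-yl)benzyl]-2,5-dihydrofuran-2-carboxylate | COC(=O)[C@@]1(Cc2ccc(O[Si](CC)(CC)CC)c(CC=C(C)C)c2)OC(=O)C(O[Si](CC)(CC)CC)=C1c1cc(O[Si](CC)(CC)CC)c(O[Si](CC)(CC)CC)c(CC=C(C)C)c1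
A1 | alternative 1 | methyl (2S)-3-{3-[(tert-butyldimethylsilyl)oxy]-4-[(2-methylbut-3-en-2-yl)oxy]phenyl}-4-[(tert-butyldimethylsilyl)oxy]-2-{4-[(2-methylbut-3-en-2-yl)oxy]benzyl}-5-oxo-2,5-dihydrofuran-2-carboxylate | COC(=O)[C@@]1(Cc2ccc(OC(C)(C)C=C)cc2)OC(=O)C(O[Si](C)(C)C(C)(C)C)=C1c1ccc(OC(C)(C)C=C)c(O[Si](C)(C)C(C)(C)C)c1
A2 | alternative 1 | methyl (2S)-3-{3-[(tert-butyldimethylsilyl)oxy]-4-hydroxy-5-(3-methylbut-2-en-1-yl)phenyl}-4-[(tert-butyldimethylsilyl)oxy]-2-[4-hydroxy-3-(3-methylbut-2-en-1-yl)benzyl]-5-oxo-2,5-dihydrofuran-2-carboxylate | COC(=O)[C@@]1(Cc2ccc(O)c(CC=C(C)C)c2)OC(=O)C(O[Si](C)(C)C(C)(C)C)=C1c1cc(O[Si](C)(C)C(C)(C)C)c(O)c(CC=C(C)C)c1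
A3 | alternative 2 | (2E)-3-[3,4-bis(methoxymethoxy)-5-(3-methylbut-2-en-1-yl)phenyl]-2-[4-(methoxymethoxy)-3-(3-methylbut-2-en-1-yl)benzyl]prop-2-en-1-ol | OC/C(Cc1ccc(OCOC)c(CC=C(C)C)c1)=C/c1cc(OCOC)c(OCOC)c(CC=C(C)C)c1
A4 | alternative 2 | ethoxycarbonylformonitrile oxide | CCOC(=O)C#[N+][O-]
A5 | alternative 2 | ethyl (4S,5S)-4-[3,4-bis(methoxymethoxy)-5-(3-methylbut-2-en-1-yl)phenyl]-5-(hydroxymethyl)-5-[4-(methoxymethoxy)-3-(3-methylbut-2-en-1-yl)benzyl]-4,5-dihydro-1,2-oxazole-3-carboxylate | CCOC(=O)C1=NO[C@@](CO)(Cc2ccc(OCOC)c(CC=C(C)C)c2)[C@H]1c1cc(OCOC)c(OCOC)c(CC=C(C)C)c1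
A6 | alternative 3 | 5-iodo-1,2-bis(methoxymethoxy)-3-(3-methylbut-2-en-1-yl)benzene | Ic1cc(OCOC)c(OCOC)c(CC=C(C)C)c1
A7 | alternative 3 | (Sa)-4-(methoxycarbonyl)-2-(methoxymethoxy)-5-[4-(methoxymethoxy)-3-(3-methylbut-2-en-1-yl)phenyl]penta-2,3-dienoic acid | OC(=O)C(OCOC)=[C@@]=C(C(=O)OC)Cc1ccc(OCOC)c(CC=C(C)C)c1
A8 | alternative 3 | methyl (2S)-3-[3,4-bis(methoxymethoxy)-5-(3-methylbut-2-en-1-yl)phenyl]-4-(methoxymethoxy)-2-[4-(methoxymethoxy)-3-(3-methylbut-2-en-1-yl)benzyl]-5-oxo-2,5-dihydrofuran-2-carboxylate | COC(=O)[C@@]1(Cc2ccc(OCOC)c(CC=C(C)C)c2)OC(=O)C(OCOC)=C1c1cc(OCOC)c(OCOC)c(CC=C(C)C)c1
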